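**Retrosynthetic overview**

1. Numbering: ring A is C1 (O-aryl), C2 (OMe), C3 (H), C4/C5/C6 (Br); ring B is C1' (ether O), C2' (OH), C3' (Br), C4' (H), C5' (Br), C6' (H). The plan rests on the run C3(H)–C4(Br)–C5(Br)–C6(Br) of ring A. Bromination of an assembled diaryl ether cannot reach this pattern because ring B reacts first, but the same pattern is already present in the chain C5–C4–C3–C2 of 2,3,4-tribromothiophene.
2. Endgame disconnections: C3'–Br and C5'–Br (phenol-directed bromination, last), the O-benzyl group at C2', O–CH3 at C2, and C2–O back to C2–B.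
3. Key disconnection: C1–C6 and C2–C3 of ring A. This is a Diels–Alder addition of 2,3,4-tribromothiophene 1,1-dioxide to the triple bond (C1≡C2) of an aryloxyethynyl pinacol boronate, followed by loss of SO2.
4. The diene comes from tetrabromothiophene by one α-debromination and S-oxidation. The dienophile comes from 2-(benzyloxy)phenol and trichloroethylene, then elimination and borylation with isopropoxy pinacol borate.
5. Ring order: ring B and the benzyl ring are bought; ring A is the only ring built (step 5).

Key step: step 5

Remark: the target has no stereocentre and no stereogenic double bond. The only stereochemical elements on the way are the E geometry of 9 and the racemic bridgeheads of 15, and both are erased later.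

**Step 1**
Reactants: 1 tetrabromothiophene
Product: 3 2,3,4-tribromothiophene, via 3,4,5-tribromo-2-thienyllithium 2 (not isolated)
Conditions: n-BuLi (1.0 equiv), Et2O, −78 °C; then H2O/THF, −78 °C to rt
Reagents that add atoms: none
Why: Halogen–metal exchange followed by protonolysis: bromine–lithium exchange is fastest at an α-carbon because the carbanion next to sulfur is the best stabilised, one equivalent of n-BuLi at low temperature should stop at the mono-lithio stage 2, and cold protonation forestalls halogen migration.

**Step 2**
Reactants: 3 2,3,4-tribromothiophene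
Product: 5 2,3,4-tribromothiophene 1,1-dioxide, via 2,3,4-tribromothiophene 1-oxide 4 (not isolated)
Conditions: (CF3CO)2O, urea·H2O2, MeCN, 0 °C to rt; cold aqueous work-up, 5 kept at −20 °C and used promptly
Reagents that add atoms: hydrogen peroxide as its urea adduct, OO.NC(N)=O, delivered through trifluoroperacetic acid, OOC(=O)C(F)(F)F
Why: Electrophilic S-oxidation by trifluoroperacetic acid, the peracid used for polybromothiophenes that are too electron-poor for milder peracids, in which sulfur is the only oxidisable site and the non-aromatic 4 is oxidised faster than 3, so it should not accumulate.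

**Step 3**
Reactants: 6 2-(benzyloxy)phenol; 7 trichloroethylene
Product: 9 1-(benzyloxy)-2-{[(E)-1,2-dichloroethenyl]oxy}benzene, via dichloroacetylene 8 (not isolated)
Conditions: K2CO3, DMF, 70 °C
Reagents that add atoms: trichloroethylene 7, ClC=C(Cl)Cl
Why: Base-mediated elimination–addition (nucleophilic vinylation of a phenol): K2CO3 dehydrochlorinates 7 to 8 at low stationary concentration, the phenoxide of 6 adds to it and the vinyl anion is protonated anti, which sets the E geometry, while the benzyl ether is inert.

**Step 4**
Reactants: 9 1-(benzyloxy)-2-{[(E)-1,2-dichloroethenyl]oxy}benzene; 10 2-isopropoxy-4,4,5,5-tetramethyl-1,3,2-dioxaborolane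
Product: 14 2-{[2-(benzyloxy)phenoxy]ethynyl}-4,4,5,5-tetramethyl-1,3,2-dioxaborolane, via chloroalkynyl ether 11 (not isolated), via lithium aryloxyacetylide 12 (not isolated), via lithium alkynyl(isopropoxy)borate 13 (not isolated)
Conditions: n-BuLi (2.1 equiv), THF, −78 to −40 °C; 10, −78 °C; HCl·Et2O (1.0 equiv), −78 °C to rt; filtration and concentration under N2, no aqueous work-up
Reagents that add atoms: 2-isopropoxy-4,4,5,5-tetramethyl-1,3,2-dioxaborolane 10, CC(C)OB1OC(C)(C)C(C)(C)O1
Why: Dehydrochlorination of the dichlorovinyl ether, chlorine–lithium exchange and electrophilic borylation of the acetylide with an alkoxyboronate form the standard alkynyl boronate synthesis, in which the single equivalent of anhydrous acid is consumed by the far more basic isopropoxide ligand of 13 before it can add to the ynol ether, and water is excluded because the push–pull alkyne is prone to protodeboronation.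

**Step 5**
Reactants: 5 2,3,4-tribromothiophene 1,1-dioxide; 14 2-{[2-(benzyloxy)phenoxy]ethynyl}-4,4,5,5-tetramethyl-1,3,2-dioxaborolane
Product: 16 2-{2-[2-(benzyloxy)phenoxy]-3,4,5-tribromophenyl}-4,4,5,5-tetramethyl-1,3,2-dioxaborolane, via bridged bicyclic sulfone 15 (not isolated)
Conditions: 5 (1.3 equiv) added slowly by syringe pump to 14, toluene, 4 Å MS, N2 sweep, 80 °C
Reagents that add atoms: none
Why: Proposed new method: the electron-poor, non-aromatic diene 5 and the oxygen-activated alkyne 14 should combine in an inverse-electron-demand Diels–Alder reaction that is concerted but strongly asynchronous, the C2–C3 bond (boron-bearing alkyne carbon to the thiophene C5–H terminus) running ahead of the C1–C6 bond (oxygen-bearing alkyne carbon to the thiophene C2–Br terminus). Ring A is closed as a six-membered carbocycle by intermolecular (4+2) cycloaddition, first inside the 7-thiabicyclo[2.2.1]heptadiene dioxide 15, whose cheletropic loss of SO2 is driven by aromatisation and gives 16 directly, with no elimination step that could cost the aryloxy group. The closest known reactions are the cycloaddition/SO2 extrusion of tetrahalothiophene 1,1-dioxides with alkynes and the cycloaddition/extrusion of alkynyl pinacol boronates with 2-pyrones and cyclopentadienones, but a thiophene dioxide has not been paired with an alkynyl boronate and a 1-aryloxyalkynyl boronate has not served as a dienophile. Regioselectivity is the one selectivity needed: oxygen donation and the vacant boron orbital polarise the alkyne in the same sense, so the boron-bearing carbon is the nucleophilic end and should attack the only unsubstituted diene terminus, which leaves the developing negative charge on the carbon that carries both bromine and the sulfonyl group, and the bulky boronate also prefers the C–H neighbour on steric grounds. The two bridgehead stereocentres of 15 form as a racemate and vanish with SO2, so no stereocontrol is required. Slow addition keeps the concentration of 5 low against self-dimerisation through its C4=C5 bond, and the sieves and gas sweep remove moisture and SO2, which would otherwise protodeboronate 14.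

**Step 6**
Reactants: 16 2-{2-[2-(benzyloxy)phenoxy]-3,4,5-tribromophenyl}-4,4,5,5-tetramethyl-1,3,2-dioxaborolane
Product: 18 2-[2-(benzyloxy)phenoxy]-3,4,5-tribromophenol, via aryl pinacol borate 17 (not isolated)
Conditions: 30% aq H2O2, 1 M NaOH, THF, 0 °C to rt; then 1 M HCl
Reagents that add atoms: hydrogen peroxide, OO
Why: Boronate oxidation: hydroperoxide adds to boron and the aryl group migrates from boron to oxygen at the same carbon, so oxygen arrives exactly at C2, and the aryl bromides, the benzyl ether and the diaryl ether are inert to cold alkaline peroxide.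

**Step 7**
Reactants: 18 2-[2-(benzyloxy)phenoxy]-3,4,5-tribromophenol
Product: 19 2-[2-(benzyloxy)phenoxy]-3,4,5-tribromoanisole
Conditions: MeI, K2CO3, acetone, 40 °C
Reagents that add atoms: iodomethane, CI
Why: Williamson ether synthesis: the acidic tribromophenol is the only nucleophilic site of 18 and its phenoxide is methylated by SN2 attack on MeI.

**Step 8**
Reactants: 19 2-[2-(benzyloxy)phenoxy]-3,4,5-tribromoanisole
Product: 21 2-(2,3,4-tribromo-6-methoxyphenoxy)phenol, via aryloxydichloroborane 20 (not isolated)
Conditions: BCl3, pentamethylbenzene, CH2Cl2, −78 °C; then H2O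
Reagents that add atoms: none
Why: Lewis-acid debenzylation with a cation scavenger: BCl3 ionises only the benzylic C–O bond at −78 °C and pentamethylbenzene captures the benzyl cation by Friedel–Crafts alkylation, so the methyl ether, the diaryl ether and all C–Br bonds (which hydrogenolysis would endanger) should survive.

**Step 9**
Reactants: 21 2-(2,3,4-tribromo-6-methoxyphenoxy)phenol
Product: 23 2,4-dibromo-6-(2,3,4-tribromo-6-methoxyphenoxy)phenol (target), via C5'-monobromide 22 (not isolated)
Conditions: Br2 (2.05 equiv), NaOAc, AcOH/CH2Cl2, 0 °C to rt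
Reagents that add atoms: bromine, BrBr
Why: Electrophilic aromatic bromination: the free C2' hydroxyl is the strongest donor and directs first to its para carbon C5' and then to its ortho carbon C3', the bridging oxygen is a weak director because its lone pair is shared with the tribromo ring, the lone C3–H of ring A sits on a ring deactivated by three bromines, and the measured amount of Br2 stops the reaction at the dibromide.

**Compound list**

1 | tetrabromothiophene | Brc1sc(Br)c(Br)c1Br | starting material
2 | 3,4,5-tribromo-2-thienyllithium | [Li]c1sc(Br)c(Br)c1Br | intermediate (not isolated)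
3 | 2,3,4-tribromothiophene | Brc1scc(Br)c1Br | intermediate
4 | 2,3,4-tribromothiophene 1-oxide (pyramidal sulfur inverts fast, no fixed configuration) | O=S1C=C(Br)C(Br)=C1Br | intermediate (not isolated)
5 | 2,3,4-tribromothiophene 1,1-dioxide | O=S1(=O)C=C(Br)C(Br)=C1Br | intermediate
6 | 2-(benzyloxy)phenol | Oc1ccccc1OCc1ccccc1 | starting material
7 | trichloroethylene | ClC=C(Cl)Cl | starting material
8 | dichloroacetylene | ClC#CCl | intermediate (not isolated)
9 | 1-(benzyloxy)-2-{[(E)-1,2-dichloroethenyl]oxy}benzene | Cl/C=C(/Cl)Oc1ccccc1OCc1ccccc1 | intermediate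
10 | 2-isopropoxy-4,4,5,5-tetramethyl-1,3,2-dioxaborolane | CC(C)OB1OC(C)(C)C(C)(C)O1 | starting material
11 | 1-(benzyloxy)-2-[(chloroethynyl)oxy]benzene | ClC#COc1ccccc1OCc1ccccc1 | intermediate (not isolated)
12 | lithium [2-(benzyloxy)phenoxy]acetylide | [Li]C#COc1ccccc1OCc1ccccc1 | intermediate (not isolated)
13 | lithium {[2-(benzyloxy)phenoxy]ethynyl}(isopropoxy)(pinacolato)borate | [Li+].CC(C)O[B-]1(C#COc2ccccc2OCc2ccccc2)OC(C)(C)C(C)(C)O1 | intermediate (not isolated)
14 | 2-{[2-(benzyloxy)phenoxy]ethynyl}-4,4,5,5-tetramethyl-1,3,2-dioxaborolane | CC1(C)OB(C#COc2ccccc2OCc2ccccc2)OC1(C)C | intermediate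
15 | rac-2-[2-(benzyloxy)phenoxy]-1,5,6-tribromo-3-(4,4,5,5-tetramethyl-1,3,2-dioxaborolan-2-yl)-7-thiabicyclo[2.2.1]hepta-2,5-diene 7,7-dioxide (one enantiomer drawn) | O=S1(=O)[C@@]2(Br)C(Br)=C(Br)[C@@H]1C(B3OC(C)(C)C(C)(C)O3)=C2Oc4ccccc4OCc5ccccc5 | intermediate (not isolated)
16 | 2-{2-[2-(benzyloxy)phenoxy]-3,4,5-tribromophenyl}-4,4,5,5-tetramethyl-1,3,2-dioxaborolane | CC1(C)OB(OC1(C)C)c1cc(Br)c(Br)c(Br)c1Oc1ccccc1OCc1ccccc1 | intermediate
17 | 2-{2-[2-(benzyloxy)phenoxy]-3,4,5-tribromophenoxy}-4,4,5,5-tetramethyl-1,3,2-dioxaborolane | CC1(C)OB(OC1(C)C)Oc1cc(Br)c(Br)c(Br)c1Oc1ccccc1OCc1ccccc1 | intermediate (not isolated)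
18 | 2-[2-(benzyloxy)phenoxy]-3,4,5-tribromophenol | Oc1cc(Br)c(Br)c(Br)c1Oc1ccccc1OCc1ccccc1 | intermediate
19 | 2-[2-(benzyloxy)phenoxy]-3,4,5-tribromoanisole | COc1cc(Br)c(Br)c(Br)c1Oc1ccccc1OCc1ccccc1 | intermediate
20 | dichloro[2-(2,3,4-tribromo-6-methoxyphenoxy)phenoxy]borane | ClB(Cl)Oc1ccccc1Oc1c(OC)cc(Br)c(Br)c1Br | intermediate (not isolated)
21 | 2-(2,3,4-tribromo-6-methoxyphenoxy)phenol | COc1cc(Br)c(Br)c(Br)c1Oc1ccccc1O | intermediate
22 | 4-bromo-2-(2,3,4-tribromo-6-methoxyphenoxy)phenol | COc1cc(Br)c(Br)c(Br)c1Oc1cc(Br)ccc1O | intermediate (not isolated)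
23 | 2,4-dibromo-6-(2,3,4-tribromo-6-methoxyphenoxy)phenol | COc1cc(Br)c(Br)c(Br)c1Oc1cc(Br)cc(Br)c1O | target

**Totals**

Total step count: 9.
Longest linear sequence: 7 steps (steps 3, 4, 5, 6, 7, 8, 9 from 6). The diene arm, steps 1 and 2, is equally long up to step 5.

**Steps most likely to fail**

**1. Step 5 (bears the label "Proposed new method:").**
- What may go wrong: self-dimerisation of the diene may outrun the cross reaction. A stepwise zwitterionic addition may divert to (2+2) adducts or to ring opening of the sulfone. SO2 and traces of water may protodeboronate the alkyne. The regioselectivity may erode.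
- Fallback (known chemistry only): it gives up the ring construction and takes ring A from the aromatic pool. It sets out from 6 and comes back at 19.
- Compound 6 is treated with Tf2O and pyridine in CH2Cl2 to give 2-(benzyloxy)phenyl trifluoromethanesulfonate F1.
- Miyaura borylation (B2pin2, PdCl2(dppf), KOAc, dioxane, 80 °C) then gives 2-[2-(benzyloxy)phenyl]-4,4,5,5-tetramethyl-1,3,2-dioxaborolane F2.
- NaIO4/NH4OAc in aqueous acetone frees [2-(benzyloxy)phenyl]boronic acid F3.
- Separately, guaiacol is tribrominated with Br2 in AcOH to 2,3,4-tribromo-6-methoxyphenol F4. The hydroxyl directs to its ortho and para carbons and the methoxy group to its para carbon, so only the C–H next to OMe remains.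
- Chan–Lam coupling of F3 with F4 (Cu(OAc)2, pyridine, 4 Å MS, CH2Cl2, air, rt) forms the O–C1' bond without touching the aryl bromides and gives 19.

**2. Step 4.**
- What may go wrong: HCl may add across the ynol ether while the borate collapses. Protodeboronation or hydration of the push–pull alkyne may occur during isolation.
- Fallback: silicon replaces boron as the placeholder for the C2 oxygen, so no acid is needed. It sets out from 9 and comes back at 18.
- Compound 9 is taken to 12 as in step 4 and quenched with ClSiMe2H to give {[2-(benzyloxy)phenoxy]ethynyl}dimethylsilane F5. This is a C-silylated ynol ether, a class that tolerates aqueous work-up and chromatography.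
- Cycloaddition with 5 under the conditions of step 5 passes through rac-2-[2-(benzyloxy)phenoxy]-1,5,6-tribromo-3-(dimethylsilyl)-7-thiabicyclo[2.2.1]hepta-2,5-diene 7,7-dioxide F6 and should give {2-[2-(benzyloxy)phenoxy]-3,4,5-tribromophenyl}dimethylsilane F7.
- The alkyne keeps the same polarity. Silicon stabilises positive charge at the oxygen-bearing carbon, and the silyl group again prefers the C–H neighbour. This cycloaddition is as untested as step 5.
- Tamao oxidation (KF, KHCO3, 30% H2O2, THF/MeOH), preceded in the flask by solvolysis of the Si–H bond, then gives 18.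

**3. Step 2.**
- What may go wrong: S-oxidation of the very electron-poor ring may be slow. Long exposure to peracid would then be needed, during which the product may dimerise through its less hindered C4=C5 bond or degrade.
- Fallback: an electron-richer silylthiophene is oxidised and the third bromine is placed after the oxidation. It sets out from 1 and comes back at 5.
- Compound 2, generated from 1 as in step 1, is trapped with Me3SiCl to give trimethyl(3,4,5-tribromothiophen-2-yl)silane F8.
- A second bromine–lithium exchange at the remaining α-bromine (n-BuLi, Et2O, −78 °C) gives [3,4-dibromo-5-(trimethylsilyl)thiophen-2-yl]lithium F9. Water protonates it to (3,4-dibromothiophen-2-yl)trimethylsilane F10.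
- mCPBA in ClCH2CH2Cl oxidises this to (3,4-dibromo-1,1-dioxidothiophen-2-yl)trimethylsilane F11.
- Bromodesilylation (Br2, AgBF4, CH2Cl2, 0 °C), a known entry to α-bromothiophene dioxides, gives 5 under mild, non-oxidising conditions, ready for immediate use.

**Further compounds**

F1 | step 5 | 2-(benzyloxy)phenyl trifluoromethanesulfonate | O=S(=O)(Oc1ccccc1OCc1ccccc1)C(F)(F)F
F2 | step 5 | 2-[2-(benzyloxy)phenyl]-4,4,5,5-tetramethyl-1,3,2-dioxaborolane | CC1(C)OB(OC1(C)C)c1ccccc1OCc1ccccc1
F3 | step 5 | [2-(benzyloxy)phenyl]boronic acid | OB(O)c1ccccc1OCc1ccccc1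
F4 | step 5 | 2,3,4-tribromo-6-methoxyphenol | COc1cc(Br)c(Br)c(Br)c1O
F5 | step 4 | {[2-(benzyloxy)phenoxy]ethynyl}dimethylsilane | C[SiH](C)C#COc1ccccc1OCc1ccccc1
F6 | step 4 | rac-2-[2-(benzyloxy)phenoxy]-1,5,6-tribromo-3-(dimethylsilyl)-7-thiabicyclo[2.2.1]hepta-2,5-diene 7,7-dioxide (one enantiomer drawn) | O=S1(=O)[C@@]2(Br)C(Br)=C(Br)[C@@H]1C([SiH](C)C)=C2Oc3ccccc3OCc4ccccc4
F7 | step 4 | {2-[2-(benzyloxy)phenoxy]-3,4,5-tribromophenyl}dimethylsilane | C[SiH](C)c1cc(Br)c(Br)c(Br)c1Oc1ccccc1OCc1ccccc1
F8 | step 2 | trimethyl(3,4,5-tribromothiophen-2-yl)silane | C[Si](C)(C)c1sc(Br)c(Br)c1Br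
F9 | step 2 | [3,4-dibromo-5-(trimethylsilyl)thiophen-2-yl]lithium | [Li]c1sc([Si](C)(C)C)c(Br)c1Br
F10 | step 2 | (3,4-dibromothiophen-2-yl)trimethylsilane | C[Si](C)(C)c1scc(Br)c1Br
F11 | step 2 | (3,4-dibromo-1,1-dioxidothiophen-2-yl)trimethylsilane | C[Si](C)(C)C1=C(Br)C(Br)=CS1(=O)=O
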